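The depside is cut at its aryl ester into two copies of one keto acid, 2,4-dihydroxy-6-(2-oxoheptyl)benzoic acid. In each benzene ring the carboxyl carbon on C1 and the CH2–C(=O)–C5H11 chain on the neighbouring C6 are the opened form of a 3-pentylisocoumarin. The C6(aryl)–CH2 bond is therefore made by coupling an ortho-iodobenzoic acid with hept-1-yne, and the carboxylate oxygen then closes the six-membered enol lactone that fixes the ketone on the second chain carbon. One pot turns 2-iodo-4,6-dimethoxybenzoic acid into 6,8-dimethoxy-3-pentylisocoumarin, which serves both halves.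

Key step: step 3

Remark on the chemistry: the target has no stereocentre and no double-bond geometry to control; both aromatic halves are the same keto acid, so one isocoumarin feeds both branches.

Step 1
Reactants: 1 1-iodo-3,5-dimethoxybenzene
Product: 3 2-iodo-4,6-dimethoxybenzaldehyde, via aryl iminium chloride 2 (not isolated)
Conditions: POCl3, DMF, 0 → 90 °C; then H2O
Reagents that add atoms: N,N-dimethylformamide, CN(C)C=O; water, O
Why: Vilsmeier–Haack formylation, in which the chloroiminium electrophile should attack the ring carbon next to iodine (para to one methoxy group, ortho to the other) rather than the more shielded carbon between the two methoxy groups, and water then hydrolyses iminium salt 2 to the aldehyde.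

Step 2
Reactants: 3 2-iodo-4,6-dimethoxybenzaldehyde
Product: 4 2-iodo-4,6-dimethoxybenzoic acid
Conditions: NaClO2, NaH2PO4, 2-methylbut-2-ene, t-BuOH/THF/H2O, 0 °C → rt
Reagents that add atoms: sodium chlorite, [Na+].[O-]Cl=O
Why: Pinnick oxidation, in which chlorous acid adds to the aldehyde and fragments to the acid while 2-methylbut-2-ene removes hypochlorous acid before it can chlorinate the electron-rich ring; the aryl iodide is inert.

Step 3
Reactants: 4 2-iodo-4,6-dimethoxybenzoic acid; 5 hept-1-yne
Product: 7 6,8-dimethoxy-3-pentyl-1H-isochromen-1-one, via 2-(hept-1-yn-1-yl)-4,6-dimethoxybenzoic acid 6 (not isolated)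
Conditions: Pd(PPh3)4 (5 mol %), ZnCl2 (1 equiv), Et3N, DMF, 100 °C (sealed tube)
Reagents that add atoms: none
Why: Zerovalent palladium inserts into the C–I bond of the triethylammonium carboxylate of 4, the heptynylzinc species formed from 5, ZnCl2 and Et3N transmetalates, and reductive elimination forges the aryl–alkynyl bond to give 6. The zinc Lewis acid (or divalent palladium) then activates the triple bond and the carboxylate oxygen adds to the alkyne carbon remote from the ring, closing the lactone by a 6-endo-dig attack, after which protonation of the vinyl–metal bond releases 7. This is the known tandem Sonogashira-type coupling–oxycyclisation of 2-iodobenzoic acids with terminal alkynes to 3-substituted isocoumarins. No stereocentre is formed. The selectivity required is 6-endo over 5-exo closure (the latter would give a hexylidene phthalide and put the ketone on the wrong carbon); it is secured by the ZnCl2 additive, by polarisation of the alkyne through the ortho carboxyl, which makes the distal carbon the electrophilic one, and by both methoxy groups lying meta to the alkyne so that they cannot reverse this bias.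

Step 4
Reactants: 7 6,8-dimethoxy-3-pentyl-1H-isochromen-1-one
Product: 8 6,8-dihydroxy-3-pentyl-1H-isochromen-1-one
Conditions: BBr3 (5 equiv), CH2Cl2, −78 °C → rt; then H2O
Reagents that add atoms: none
Why: Lewis-acid ether cleavage, in which BBr3 complexes each methoxy oxygen and bromide removes the methyl group by SN2 (the peri methoxy group first, through chelation to the lactone carbonyl), while the enol lactone is of a type that tolerates these conditions.

Step 5
Reactants: 8 6,8-dihydroxy-3-pentyl-1H-isochromen-1-one
Product: 9 2,4-dihydroxy-6-(2-oxoheptyl)benzoic acid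
Conditions: 2 M aq. KOH, 70 °C, N2; then 2 M HCl, 0 °C, to pH 2, immediate extraction
Reagents that add atoms: potassium hydroxide, [K+].[OH-]
Why: Saponification of the enol lactone, in which hydroxide adds to C1 and the ring opens to a carboxylate and an enolate that tautomerises to the ketone on the carbon that carried the ring oxygen; cold acidification should free the keto acid without the heating that would re-close the lactone or decarboxylate the β-resorcylic acid.

Step 6
Reactants: 9 2,4-dihydroxy-6-(2-oxoheptyl)benzoic acid
Product: 10 benzyl 2,4-dihydroxy-6-(2-oxoheptyl)benzoate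
Conditions: BnBr (1.05 equiv), KHCO3 (1.1 equiv), DMF, rt
Reagents that add atoms: benzyl bromide, BrCc1ccccc1
Why: Chemoselective carboxylate O-alkylation (SN2), since hydrogen carbonate deprotonates only the carboxylic acid and benzyl bromide therefore gives the ester and leaves both phenols free, as is routine for orsellinic-type acids.

Step 7
Reactants: 9 2,4-dihydroxy-6-(2-oxoheptyl)benzoic acid
Product: 11 benzyl 2,4-bis(benzyloxy)-6-(2-oxoheptyl)benzoate
Conditions: BnBr (3.5 equiv), K2CO3 (4 equiv), DMF, rt → 50 °C
Reagents that add atoms: benzyl bromide, BrCc1ccccc1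
Why: Exhaustive Williamson etherification together with carboxylate alkylation, in which carbonate deprotonates the acid and both phenols and each anion is benzylated by SN2 (the hydrogen-bonded 2-hydroxyl last, hence the gentle warming), while the weakly acidic CH2 next to the ketone is not deprotonated by carbonate.

Step 8
Reactants: 11 benzyl 2,4-bis(benzyloxy)-6-(2-oxoheptyl)benzoate
Product: 12 benzyl 2,4-bis(benzyloxy)-6-[(2-pentyl-1,3-dioxolan-2-yl)methyl]benzoate
Conditions: (TMSOCH2)2 (3 equiv), TMSOTf (0.1 equiv), CH2Cl2, −78 → −20 °C; then pyridine, aq. NaHCO3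
Reagents that add atoms: 1,2-bis(trimethylsilyloxy)ethane, C[Si](C)(C)OCCO[Si](C)(C)C
Why: Ketalisation under Noyori conditions, in which catalytic TMSOTf activates the unhindered dialkyl ketone toward the bis-silyl ether of ethylene glycol and formation of hexamethyldisiloxane drives dioxolane closure at low temperature, which should suppress acid-promoted attack of the neighbouring ester on the activated ketone.

Step 9
Reactants: 12 benzyl 2,4-bis(benzyloxy)-6-[(2-pentyl-1,3-dioxolan-2-yl)methyl]benzoate
Product: 13 2,4-bis(benzyloxy)-6-[(2-pentyl-1,3-dioxolan-2-yl)methyl]benzoic acid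
Conditions: KOH, DMSO/H2O (4:1), 90 °C; then 1 M HCl, 0 °C, to pH 3, immediate extraction
Reagents that add atoms: potassium hydroxide, [K+].[OH-]
Why: Ester saponification by acyl–oxygen cleavage, for which hydroxide in aqueous DMSO is reactive enough to hydrolyse the doubly ortho-substituted benzyl ester while the dioxolane and the benzyl ethers are inert to base; the brief cold acidification is meant to leave the ketal in place.

Step 10
Reactants: 13 2,4-bis(benzyloxy)-6-[(2-pentyl-1,3-dioxolan-2-yl)methyl]benzoic acid; 10 benzyl 2,4-dihydroxy-6-(2-oxoheptyl)benzoate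
Product: 14 benzyl 4-({2,4-bis(benzyloxy)-6-[(2-pentyl-1,3-dioxolan-2-yl)methyl]benzoyl}oxy)-2-hydroxy-6-(2-oxoheptyl)benzoate
Conditions: DCC (1.2 equiv), DMAP (0.2 equiv), CH2Cl2, 0 °C → rt
Reagents that add atoms: none
Why: Steglich esterification, in which carbodiimide activation and DMAP acyl transfer should deliver the acyl group to the 4-hydroxyl of 10 (the more acidic, unencumbered phenol) because the 2-hydroxyl is locked in a hydrogen bond to the benzyl ester carbonyl; the dioxolane keeps the activated acid from closing onto its own ketone as an enol lactone.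

Step 11
Reactants: 14 benzyl 4-({2,4-bis(benzyloxy)-6-[(2-pentyl-1,3-dioxolan-2-yl)methyl]benzoyl}oxy)-2-hydroxy-6-(2-oxoheptyl)benzoate
Product: 15 benzyl 4-{[2,4-bis(benzyloxy)-6-(2-oxoheptyl)benzoyl]oxy}-2-hydroxy-6-(2-oxoheptyl)benzoate
Conditions: 1 M aq. HCl, THF, rt
Reagents that add atoms: water, O
Why: Acid-catalysed ketal hydrolysis through the oxocarbenium ion and the hemiketal, under conditions to which benzyl ethers, the benzyl ester and the hindered aryl ester are stable at room temperature.

Step 12
Reactants: 15 benzyl 4-{[2,4-bis(benzyloxy)-6-(2-oxoheptyl)benzoyl]oxy}-2-hydroxy-6-(2-oxoheptyl)benzoate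
Product: 16 4-{[2,4-dihydroxy-6-(2-oxoheptyl)benzoyl]oxy}-2-hydroxy-6-(2-oxoheptyl)benzoic acid
Conditions: H2 (1 atm), 10% Pd/C, EtOAc, rt
Reagents that add atoms: none
Why: Heterogeneous hydrogenolysis, which should cleave the two benzyl aryl ethers and the benzyl ester at their benzylic C–O bonds under neutral conditions and leave the ketones, the aryl ester and the arene rings untouched, so that the sensitive keto acid is released last.

Compound list
1 | 1-iodo-3,5-dimethoxybenzene | COc1cc(I)cc(OC)c1 | starting material
2 | [(2-iodo-4,6-dimethoxyphenyl)methylidene]dimethylammonium chloride | COc1cc(I)c(C=[N+](C)C)c(OC)c1.[Cl-] | intermediate (not isolated)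
3 | 2-iodo-4,6-dimethoxybenzaldehyde | COc1cc(I)c(C=O)c(OC)c1 | intermediate
4 | 2-iodo-4,6-dimethoxybenzoic acid | COc1cc(I)c(C(=O)O)c(OC)c1 | intermediate
5 | hept-1-yne | C#CCCCCC | starting material
6 | 2-(hept-1-yn-1-yl)-4,6-dimethoxybenzoic acid | CCCCCC#Cc1cc(OC)cc(OC)c1C(=O)O | intermediate (not isolated)
7 | 6,8-dimethoxy-3-pentyl-1H-isochromen-1-one | CCCCCc1cc2cc(OC)cc(OC)c2c(=O)o1 | intermediate
8 | 6,8-dihydroxy-3-pentyl-1H-isochromen-1-one | CCCCCc1cc2cc(O)cc(O)c2c(=O)o1 | intermediate
9 | 2,4-dihydroxy-6-(2-oxoheptyl)benzoic acid | CCCCCC(=O)Cc1cc(O)cc(O)c1C(=O)O | intermediate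
10 | benzyl 2,4-dihydroxy-6-(2-oxoheptyl)benzoate | CCCCCC(=O)Cc1cc(O)cc(O)c1C(=O)OCc1ccccc1 | intermediate
11 | benzyl 2,4-bis(benzyloxy)-6-(2-oxoheptyl)benzoate | CCCCCC(=O)Cc1cc(OCc2ccccc2)cc(OCc2ccccc2)c1C(=O)OCc1ccccc1 | intermediate
12 | benzyl 2,4-bis(benzyloxy)-6-[(2-pentyl-1,3-dioxolan-2-yl)methyl]benzoate | CCCCCC1(Cc2cc(OCc3ccccc3)cc(OCc3ccccc3)c2C(=O)OCc2ccccc2)OCCO1 | intermediate
13 | 2,4-bis(benzyloxy)-6-[(2-pentyl-1,3-dioxolan-2-yl)methyl]benzoic acid | CCCCCC1(Cc2cc(OCc3ccccc3)cc(OCc3ccccc3)c2C(O)=O)OCCO1 | intermediate
14 | benzyl 4-({2,4-bis(benzyloxy)-6-[(2-pentyl-1,3-dioxolan-2-yl)methyl]benzoyl}oxy)-2-hydroxy-6-(2-oxoheptyl)benzoate | CCCCCC(=O)Cc1cc(OC(=O)c2c(OCc3ccccc3)cc(OCc3ccccc3)cc2CC2(CCCCC)OCCO2)cc(O)c1C(=O)OCc1ccccc1 | intermediate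
15 | benzyl 4-{[2,4-bis(benzyloxy)-6-(2-oxoheptyl)benzoyl]oxy}-2-hydroxy-6-(2-oxoheptyl)benzoate | CCCCCC(=O)Cc1cc(OC(=O)c2c(OCc3ccccc3)cc(OCc3ccccc3)cc2CC(=O)CCCCC)cc(O)c1C(=O)OCc1ccccc1 | intermediate
16 | 4-{[2,4-dihydroxy-6-(2-oxoheptyl)benzoyl]oxy}-2-hydroxy-6-(2-oxoheptyl)benzoic acid (CNP0165432.0) | CCCCCC(=O)Cc1cc(OC(=O)c2c(O)cc(O)cc2CC(=O)CCCCC)cc(O)c1C(=O)O | target

Total step count: 12.
Longest linear sequence: 11 steps (steps 1–5, then 7–12) from 1; step 6 is a one-step branch from 9.

Steps most likely to fail

Step 3. The carboxylate may close onto the proximal alkyne carbon (5-exo-dig), or the electron-rich, doubly ortho-substituted benzoate may lose CO2 at 100 °C before coupling. The fallback separates coupling from ring closure. Setting out from 4, methylation (MeI, K2CO3, DMF) would give methyl 2-iodo-4,6-dimethoxybenzoate F1. An ordinary Sonogashira coupling with 5 (PdCl2(PPh3)2, CuI, Et3N, THF, 50 °C) would then give methyl 2-(hept-1-yn-1-yl)-4,6-dimethoxybenzoate F2. Saponification (LiOH, aq. dioxane, 60 °C) would deliver acid 6, now isolated, and catalytic TfOH in CH2Cl2 at rt would close it by Brønsted-acid-promoted 6-endo-dig lactonisation, rejoining the route at 7.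

Step 10. Acyl transfer from the activated, doubly ortho-substituted acid may be slower than its rearrangement to an unreactive N-acylurea, so the esterification may stall. The fallback uses a preformed, compact acyl donor. Setting out from 13, cyanuric fluoride and pyridine in CH2Cl2 at −10 °C would give 2,4-bis(benzyloxy)-6-[(2-pentyl-1,3-dioxolan-2-yl)methyl]benzoyl fluoride F3, which is formed under basic conditions that spare the ketal. Reaction of this acyl fluoride with 10 (Et3N, DMAP cat., CH2Cl2, rt) would acylate the 4-hydroxyl and rejoin the route at 14.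

Step 11. During ketal hydrolysis the oxocarbenium ion or the freed ketone enol may be captured by the neighbouring aryl ester carbonyl, cleaving the depside link with closure of a lactone. The fallback reverses the order of the two deprotections. Setting out from 14, hydrogenolysis (H2, 10% Pd/C, EtOAc, rt) would give 4-({2,4-dihydroxy-6-[(2-pentyl-1,3-dioxolan-2-yl)methyl]benzoyl}oxy)-2-hydroxy-6-(2-oxoheptyl)benzoic acid F4. In F4 the depside carbonyl is deactivated by the hydrogen bond from the free ortho hydroxyl and by conjugation with two phenolic oxygens. Mild hydrolysis (0.5 M aq. HCl, THF, rt) would then remove the ketal and arrive directly at 16.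

Further compounds
F1 | step 3 | methyl 2-iodo-4,6-dimethoxybenzoate | COc1cc(I)c(C(=O)OC)c(OC)c1
F2 | step 3 | methyl 2-(hept-1-yn-1-yl)-4,6-dimethoxybenzoate | CCCCCC#Cc1cc(OC)cc(OC)c1C(=O)OC
F3 | step 10 | 2,4-bis(benzyloxy)-6-[(2-pentyl-1,3-dioxolan-2-yl)methyl]benzoyl fluoride | CCCCCC1(Cc2cc(OCc3ccccc3)cc(OCc3ccccc3)c2C(F)=O)OCCO1
F4 | step 11 | 4-({2,4-dihydroxy-6-[(2-pentyl-1,3-dioxolan-2-yl)methyl]benzoyl}oxy)-2-hydroxy-6-(2-oxoheptyl)benzoic acid | CCCCCC(=O)Cc1cc(OC(=O)c2c(O)cc(O)cc2CC2(CCCCC)OCCO2)cc(O)c1C(=O)O
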